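## Retrosynthetic overview

1. Target ⇒ hydrogenolysis of five benzyl ethers and O‑alkyl cleavage of two methyl esters ⇒ fully protected all‑trans cyclobutane.
2. Cyclobutane ⇒ ring contraction. Nitrogen is excised as N2 through an isodiazene from an all‑trans 3,5‑diarylpyrrolidine‑2,4‑dicarboxylate, and the C1–C2 bond forms with retention.
3. All‑trans pyrrolidine ⇒ its C5 epimer by a thermodynamic radical C–H epimerisation (new) ⇒ silver/QUINAP Michael–Mannich annulation of a glycine aldimine with protected methyl rosmarinate, which fixes the absolute configuration.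
4. Rosmarinate ⇒ cinnamic acid (Heck, acrylic acid) plus aryl lactate (aryl Grignard, methyl (R)‑glycidate), both from catechol through one aryl bromide. Aldimine ⇒ 4‑bromophenol, DMF and glycine methyl ester.
5. Ring order: the pyrrolidine is built first and is then contracted to the cyclobutane.

QUINAP is used as the enantiomer that delivers the (2R,3S,4R,5S) endo series drawn here; the first run settles the choice.

## Route

Step 1
Reactants: 1 catechol
Product: 2 1,2-bis(benzyloxy)benzene
Conditions: BnBr (2.2 equiv), K2CO3 (3 equiv), DMF, 60 °C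
Reagents that add atoms: benzyl bromide, BrCc1ccccc1
Why: Williamson ether synthesis alkylates both phenoxides and masks the oxidation‑prone catechol with groups that leave by hydrogenolysis at the end.

Step 2
Reactants: 2 1,2-bis(benzyloxy)benzene
Product: 3 4-bromo-1,2-bis(benzyloxy)benzene
Conditions: NBS (1.0 equiv), MeCN, 0 °C to rt, dark
Reagents that add atoms: N-bromosuccinimide, O=C1CCC(=O)N1Br
Why: Electrophilic aromatic bromination goes para to one alkoxy group, the only unhindered activated position, and one equivalent of NBS stops at the monobromide.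

Step 3
Reactants: 3 4-bromo-1,2-bis(benzyloxy)benzene; 4 methyl (2R)-oxirane-2-carboxylate (methyl (R)-glycidate)
Product: 6 methyl (2R)-3-[3,4-bis(benzyloxy)phenyl]-2-hydroxypropanoate, via arylmagnesium bromide 5 (not isolated)
Conditions: 3 (1.3 equiv), Mg, THF, reflux; CuI (10 mol %), −40 °C; 4, −40 to −20 °C; then cold 1 M HCl
Reagents that add atoms: none
Why: Copper‑catalysed SN2 opening of the epoxide at its unsubstituted carbon by the Grignard reagent outruns ester attack at low temperature and does not touch the C2–O stereocentre of the chiral‑pool glycidate, so (R) is carried over.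

Step 4
Reactants: 3 4-bromo-1,2-bis(benzyloxy)benzene; 7 acrylic acid
Product: 8 (E)-3-[3,4-bis(benzyloxy)phenyl]prop-2-enoic acid
Conditions: Pd(OAc)2 (2 mol %), P(o-tol)3 (6 mol %), Et3N (3 equiv), DMF, 100 °C; then 1 M HCl
Reagents that add atoms: none
Why: In the Mizoroki–Heck reaction, syn carbopalladation followed by syn β‑hydride elimination gives only the (E)‑cinnamic acid.

Step 5
Reactants: 6 methyl (2R)-3-[3,4-bis(benzyloxy)phenyl]-2-hydroxypropanoate; 8 (E)-3-[3,4-bis(benzyloxy)phenyl]prop-2-enoic acid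
Product: 9 methyl (2R)-3-[3,4-bis(benzyloxy)phenyl]-2-({(2E)-3-[3,4-bis(benzyloxy)phenyl]prop-2-enoyl}oxy)propanoate (tetra-O-benzyl methyl rosmarinate)
Conditions: DCC (1.2 equiv), DMAP (0.2 equiv), CH2Cl2, 0 °C to rt
Reagents that add atoms: none
Why: Steglich esterification acylates the secondary alcohol on oxygen without breaking its C–O bond, so the (R) centre is kept.

Step 6
Reactants: 10 4-bromophenol
Product: 11 1-(benzyloxy)-4-bromobenzene
Conditions: BnBr (1.1 equiv), K2CO3 (1.5 equiv), DMF, 60 °C
Reagents that add atoms: benzyl bromide, BrCc1ccccc1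
Why: Williamson ether synthesis removes the acidic O–H before lithiation and uses the same final deprotection as the catechol ethers.

Step 7
Reactants: 11 1-(benzyloxy)-4-bromobenzene
Product: 13 4-(benzyloxy)benzaldehyde, via aryllithium 12 (not isolated)
Conditions: nBuLi (1.05 equiv), THF, −78 °C; DMF (1.5 equiv), −78 to 0 °C; then 1 M HCl
Reagents that add atoms: N,N-dimethylformamide, CN(C)C=O
Why: Bromine–lithium exchange followed by formylation with DMF (Bouveault aldehyde synthesis) is fast at −78 °C and places the aldehyde exactly at the former C–Br carbon.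

Step 8
Reactants: 13 4-(benzyloxy)benzaldehyde; 14 glycine methyl ester hydrochloride; 9 tetra-O-benzyl methyl rosmarinate
Product: 16 4-{(2R)-3-[3,4-bis(benzyloxy)phenyl]-1-methoxy-1-oxopropan-2-yl} 2-methyl (2R,3S,4R,5S)-5-[4-(benzyloxy)phenyl]-3-[3,4-bis(benzyloxy)phenyl]pyrrolidine-2,4-dicarboxylate (endo adduct: groups at C2/C4/C5 cis; C3 aryl trans to them), via glycinate aldimine 15 (not isolated)
Conditions: 13 (1.3 equiv), 14 (1.35 equiv), Et3N (1.4 equiv), 4 Å MS, THF, rt; filtered by cannula onto 9, AgOAc (5 mol %), QUINAP (5.5 mol %, enantiomer chosen for the ring configuration of 16), iPr2NEt (10 mol %), THF, −20 to 0 °C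
Reagents that add atoms: none
Why: Condensation gives the (E)‑aldimine, which once deprotonated on silver adds to the cinnamate β‑carbon and closes by an intramolecular Mannich reaction (catalytic asymmetric formal 1,3‑dipolar cycloaddition, a catalyst type that accepts β‑aryl acrylates), the endo arrangement placing the C2, C4 and C5 groups cis with the alkene‑derived C3/C4 pair trans and the ligand fixing the absolute sense, while the minor facial isomer is a diastereomer because of the chiral ester and is removed on silica.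

Step 9
Reactants: 16 endo pyrrolidine (2R,3S,4R,5S)
Product: 18 4-{(2R)-3-[3,4-bis(benzyloxy)phenyl]-1-methoxy-1-oxopropan-2-yl} 2-methyl (2R,3S,4R,5R)-5-[4-(benzyloxy)phenyl]-3-[3,4-bis(benzyloxy)phenyl]pyrrolidine-2,4-dicarboxylate (all-trans: every pair of neighbours trans; the two aryls cis to each other), via C5 radical 17 (not isolated)
Conditions: [Ir(dF(CF3)ppy)2(dtbbpy)]PF6 (1 mol %), PhSH (1 equiv), THF–MeOH 1:1, 450 nm LEDs, rt, Ar
Reagents that add atoms: none
Why: Proposed new method: the photogenerated phenylthiyl radical reversibly abstracts the weak, hydridic α‑amino C–H bonds (benzylic C5–H, captodative C2–H) and PhSH returns hydrogen to either face of the planar radical, so C5 (and C2) equilibrate while the strong, electron‑poor C4–H and the side‑chain α‑acyloxy C–H are polarity‑mismatched and stay fixed as anchors, which funnels the 4,5‑cis endo isomer into the all‑trans thermodynamic minimum and thereby sets the future C2 of the cyclobutane; the closest known reaction type is the light‑driven iridium/thiol epimerisation of substituted piperidines to their most stable diastereomer, not yet shown on N–H 5‑arylprolinates from azomethine‑ylide chemistry.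

Step 10
Reactants: 18 all-trans pyrrolidine (2R,3S,4R,5R)
Product: 21 3-{(2R)-3-[3,4-bis(benzyloxy)phenyl]-1-methoxy-1-oxopropan-2-yl} 1-methyl (1R,2R,3S,4S)-2-[4-(benzyloxy)phenyl]-4-[3,4-bis(benzyloxy)phenyl]cyclobutane-1,3-dicarboxylate (all-trans), via isodiazene 19 (not isolated), via 1,4-diradical 20 (not isolated)
Conditions: N-(benzyloxy)-N-(pivaloyloxy)-4-(trifluoromethyl)benzamide (1.5 equiv), THF, 45 °C
Reagents that add atoms: none
Why: In this nitrogen‑deletion ring contraction the amine attacks the anomeric amide at nitrogen, loss of pivalate and of the benzyl ester gives the isodiazene, N2 leaves, and the singlet 1,4‑diradical (one benzylic and one α‑ester terminus) closes the new C–C bond faster than bond rotation, so the all‑trans pyrrolidine is copied with retention into the (1R,2R,3S,4S) cyclobutane under non‑oxidising, ammonia‑free conditions that spare the electron‑rich arenes and the esters.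

Step 11
Reactants: 21 protected all-trans cyclobutane
Product: 22 (1R,2R,3S,4S)-2-[4-(benzyloxy)phenyl]-4-[3,4-bis(benzyloxy)phenyl]-3-({(1R)-2-[3,4-bis(benzyloxy)phenyl]-1-carboxyethoxy}carbonyl)cyclobutane-1-carboxylic acid
Conditions: LiI (12 equiv), pyridine, 100 °C; then 1 M HCl
Reagents that add atoms: none
Why: In this nucleophilic O‑alkyl ester cleavage (SN2 of iodide at methyl, lithium‑assisted) only the two methyl esters offer an unhindered sp3 carbon, so the hindered ring ester is freed as easily as the side‑chain one while the secondary‑alkyl ester link, the benzyl ethers and all stereocentres are left alone.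

Step 12
Reactants: 22 penta-O-benzyl diacid
Product: 23 (1R,2R,3S,4S)-3-{[(1R)-1-carboxy-2-(3,4-dihydroxyphenyl)ethoxy]carbonyl}-4-(3,4-dihydroxyphenyl)-2-(4-hydroxyphenyl)cyclobutane-1-carboxylic acid (target)
Conditions: H2 (1 atm), Pd/C (10 wt %), THF–MeOH, rt; filtration under Ar
Reagents that add atoms: none
Why: Catalytic hydrogenolysis cleaves the five O‑benzyl bonds under neutral conditions that touch neither the ester link, the cyclobutane nor any stereocentre.

## Compound list

1 | catechol | Oc1ccccc1O | starting material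
2 | 1,2-bis(benzyloxy)benzene | c1ccc(COc2ccccc2OCc2ccccc2)cc1 | intermediate
3 | 4-bromo-1,2-bis(benzyloxy)benzene | Brc1ccc(OCc2ccccc2)c(OCc2ccccc2)c1 | intermediate
4 | methyl (2R)-oxirane-2-carboxylate | COC(=O)[C@H]1CO1 | starting material
5 | [3,4-bis(benzyloxy)phenyl]magnesium bromide | Br[Mg]c1ccc(OCc2ccccc2)c(OCc2ccccc2)c1 | intermediate (not isolated)
6 | methyl (2R)-3-[3,4-bis(benzyloxy)phenyl]-2-hydroxypropanoate | COC(=O)[C@H](O)Cc1ccc(OCc2ccccc2)c(OCc2ccccc2)c1 | intermediate
7 | acrylic acid | C=CC(=O)O | starting material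
8 | (E)-3-[3,4-bis(benzyloxy)phenyl]prop-2-enoic acid | OC(=O)/C=C/c1ccc(OCc2ccccc2)c(OCc2ccccc2)c1 | intermediate
9 | tetra-O-benzyl methyl (R)-rosmarinate | O=C(/C=C/c1ccc(OCc2ccccc2)c(OCc2ccccc2)c1)O[C@H](Cc1ccc(OCc2ccccc2)c(OCc2ccccc2)c1)C(=O)OC | intermediate
10 | 4-bromophenol | Oc1ccc(Br)cc1 | starting material
11 | 1-(benzyloxy)-4-bromobenzene | Brc1ccc(OCc2ccccc2)cc1 | intermediate
12 | [4-(benzyloxy)phenyl]lithium | [Li]c1ccc(OCc2ccccc2)cc1 | intermediate (not isolated)
13 | 4-(benzyloxy)benzaldehyde | O=Cc1ccc(OCc2ccccc2)cc1 | intermediate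
14 | glycine methyl ester hydrochloride | COC(=O)CN.Cl | starting material
15 | methyl (E)-N-[4-(benzyloxy)benzylidene]glycinate | COC(=O)C/N=C/c1ccc(OCc2ccccc2)cc1 | intermediate (not isolated)
16 | endo pyrrolidine, (2R,3S,4R,5S), (R) side chain | COC(=O)[C@@H]1N[C@H](c2ccc(OCc3ccccc3)cc2)[C@H](C(=O)O[C@H](Cc2ccc(OCc3ccccc3)c(OCc3ccccc3)c2)C(=O)OC)[C@H]1c1ccc(OCc2ccccc2)c(OCc2ccccc2)c1 | intermediate
17 | C5-centred α-amino benzylic radical of 16/18 | COC(=O)[C@@H]1N[C](c2ccc(OCc3ccccc3)cc2)[C@H](C(=O)O[C@H](Cc2ccc(OCc3ccccc3)c(OCc3ccccc3)c2)C(=O)OC)[C@H]1c1ccc(OCc2ccccc2)c(OCc2ccccc2)c1 | intermediate (not isolated)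
18 | all-trans pyrrolidine, (2R,3S,4R,5R), (R) side chain | COC(=O)[C@@H]1N[C@@H](c2ccc(OCc3ccccc3)cc2)[C@H](C(=O)O[C@H](Cc2ccc(OCc3ccccc3)c(OCc3ccccc3)c2)C(=O)OC)[C@H]1c1ccc(OCc2ccccc2)c(OCc2ccccc2)c1 | intermediate
19 | isodiazene (1,1-diazene) of 18 | COC(=O)[C@@H]1[N+](=[N-])[C@@H](c2ccc(OCc3ccccc3)cc2)[C@H](C(=O)O[C@H](Cc2ccc(OCc3ccccc3)c(OCc3ccccc3)c2)C(=O)OC)[C@H]1c1ccc(OCc2ccccc2)c(OCc2ccccc2)c1 | intermediate (not isolated)
20 | 1,4-diradical after loss of N2 | COC(=O)[CH][C@H](c1ccc(OCc2ccccc2)c(OCc2ccccc2)c1)[C@@H](C(=O)O[C@H](Cc1ccc(OCc2ccccc2)c(OCc2ccccc2)c1)C(=O)OC)[CH]c1ccc(OCc2ccccc2)cc1 | intermediate (not isolated)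
21 | protected all-trans cyclobutane, (1R,2R,3S,4S), (R) side chain, two methyl esters | COC(=O)[C@@H]1[C@@H](c2ccc(OCc3ccccc3)cc2)[C@H](C(=O)O[C@H](Cc2ccc(OCc3ccccc3)c(OCc3ccccc3)c2)C(=O)OC)[C@H]1c1ccc(OCc2ccccc2)c(OCc2ccccc2)c1 | intermediate
22 | penta-O-benzyl diacid, (1R,2R,3S,4S), (R) side chain | OC(=O)[C@@H]1[C@@H](c2ccc(OCc3ccccc3)cc2)[C@H](C(=O)O[C@H](Cc2ccc(OCc3ccccc3)c(OCc3ccccc3)c2)C(=O)O)[C@H]1c1ccc(OCc2ccccc2)c(OCc2ccccc2)c1 | intermediate
23 | CNP0270917.1 | O=C(O)[C@@H]1[C@@H](c2ccc(O)cc2)[C@H](C(=O)O[C@H](Cc2ccc(O)c(O)c2)C(=O)O)[C@H]1c1ccc(O)c(O)c1 | target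

## Step count and weak points

Total: 12 steps. Longest linear sequence: 9 steps (1 → 2 → 3 → 6 → 9 → 16 → 18 → 21 → 22 → 23).

**Most likely to fail, first: step 9 (the new reaction).**
- The C5 or C2 radical may be oxidised on to the 1‑pyrroline or pyrrole, or the equilibrium ratio may be modest.
- The fallback uses known chemistry only. It sets out from 3 and 15 and comes back at 21.
- It moves the correction of configuration to a stage where no base‑sensitive side chain is present.
- A Heck reaction of 3 with methyl acrylate gives methyl (E)-3-[3,4-bis(benzyloxy)phenyl]prop-2-enoate F1.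
- Compounds 15 and F1, with the exo‑selective silver amide catalyst AgN(SiMe3)2/DTBM‑SEGPHOS, give the exo pyrrolidine diester F2. In F2 the two aryls are cis and the C2 ester is cis to both.
- The same anomeric amide contracts F2 with retention to the cyclobutane diester F3.
- LiOH (1 equiv, THF–H2O, 0 °C) hydrolyses only the exposed ester that lies trans to both aryls, giving the monoacid F4.
- NaOMe in MeOH at reflux epimerises the crowded C1 ester to the all‑trans monoacid F5.
- Steglich esterification of F5 with 6 gives 21.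

**Second: step 10.**
- The nitrogen is flanked by two substituted carbons and deactivated by the ester, so it may attack the bulky amide slowly.
- The isodiazene can tautomerise to a hydrazone, and the diradical can fragment into two cinnamates.
- The fallback sets out from 18 and comes back at 19, and so at 21. It builds the N–N bond with the smallest possible electrophile and triggers N2 loss separately.
- tBuONO (CH2Cl2, rt) gives the N‑nitrosopyrrolidine F6.
- Zn/AcOH reduces F6 to the N‑aminopyrrolidine F7.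
- PhI(OAc)2 (CH2Cl2, 0 °C) oxidises F7 to 19, which loses N2 to give 21.

**Third: step 8.**
- The electron‑rich, bulky cinnamate is a weak acceptor, so conversion or facial selectivity may be low.
- The fallback sets out from 15 and 9 and comes back at 16. It gives up catalyst control in favour of a more nucleophilic stoichiometric ylide plus separation.
- LiBr (1.5 equiv)/Et3N (1.2 equiv) in THF at rt generates the N‑lithiated azomethine ylide, which adds endo‑selectively but without facial bias.
- The (R) side chain makes the two endo products diastereomers. Compound 16 is therefore separated by chromatography or crystallisation from the ring‑antipodal endo diastereomer F8.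

## Further compounds

F1 | step 9 | methyl (E)-3-[3,4-bis(benzyloxy)phenyl]prop-2-enoate | COC(=O)/C=C/c1ccc(OCc2ccccc2)c(OCc2ccccc2)c1
F2 | step 9 | dimethyl (2S,3S,4R,5R)-5-[4-(benzyloxy)phenyl]-3-[3,4-bis(benzyloxy)phenyl]pyrrolidine-2,4-dicarboxylate (exo adduct) | COC(=O)[C@H]1N[C@@H](c2ccc(OCc3ccccc3)cc2)[C@H](C(=O)OC)[C@H]1c1ccc(OCc2ccccc2)c(OCc2ccccc2)c1
F3 | step 9 | dimethyl 2-[4-(benzyloxy)phenyl]-4-[3,4-bis(benzyloxy)phenyl]cyclobutane-1,3-dicarboxylate, aryls cis, C1 ester cis and C3 ester trans to both aryls | COC(=O)[C@H]1[C@@H](c2ccc(OCc3ccccc3)cc2)[C@H](C(=O)OC)[C@H]1c1ccc(OCc2ccccc2)c(OCc2ccccc2)c1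
F4 | step 9 | C3 monoacid of F3 (C1 methyl ester still cis to both aryls) | COC(=O)[C@H]1[C@@H](c2ccc(OCc3ccccc3)cc2)[C@H](C(=O)O)[C@H]1c1ccc(OCc2ccccc2)c(OCc2ccccc2)c1
F5 | step 9 | all-trans monoacid (C1 methyl ester epimerised, C3 acid free) | COC(=O)[C@@H]1[C@@H](c2ccc(OCc3ccccc3)cc2)[C@H](C(=O)O)[C@H]1c1ccc(OCc2ccccc2)c(OCc2ccccc2)c1
F6 | step 10 | N-nitroso derivative of 18 | COC(=O)[C@@H]1N(N=O)[C@@H](c2ccc(OCc3ccccc3)cc2)[C@H](C(=O)O[C@H](Cc2ccc(OCc3ccccc3)c(OCc3ccccc3)c2)C(=O)OC)[C@H]1c1ccc(OCc2ccccc2)c(OCc2ccccc2)c1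
F7 | step 10 | N-amino derivative of 18 | COC(=O)[C@@H]1N(N)[C@@H](c2ccc(OCc3ccccc3)cc2)[C@H](C(=O)O[C@H](Cc2ccc(OCc3ccccc3)c(OCc3ccccc3)c2)C(=O)OC)[C@H]1c1ccc(OCc2ccccc2)c(OCc2ccccc2)c1
F8 | step 8 | ring-antipodal endo diastereomer of 16, (2S,3R,4S,5R) ring with (R) side chain | COC(=O)[C@H]1N[C@@H](c2ccc(OCc3ccccc3)cc2)[C@@H](C(=O)O[C@H](Cc2ccc(OCc3ccccc3)c(OCc3ccccc3)c2)C(=O)OC)[C@@H]1c1ccc(OCc2ccccc2)c(OCc2ccccc2)c1
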